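**Retrosynthetic overview**
1. Target 23 ⇐ 21 by the C11–O bond: singlet-oxygen ene reaction of the 7(11)-en-8-one, which also moves the alkene to C6–C7.
2. 21 ⇐ 16 by the C3–O and C4–O bonds: α-face syn-hydroxy-angeloyloxylation of the 3-ene with peroxide 18, then acetylation of the tertiary hydroxyl.
3. 16 ⇐ 11 + acetone (aldol addition, dehydration); 11 ⇐ enone 7 by reductive removal of the C3 oxygen, which sets the trans ring fusion.
4. 7 ⇐ 1 + 3 by asymmetric Michael addition and aldol condensation; ring B is bought as cyclohexanone 1, ring A is closed second.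

Assumption: racemic 1, (R)-1-phenylethylamine, ethyl vinyl ketone, acetone and angelic acid are catalogue compounds; atom numbers and α/β follow eudesmane numbering, with the C10 methyl as β.

**Step 1**
Reactants: 1 7-methyl-1,4-dioxaspiro[4.5]decan-8-one (racemic); 2 (R)-1-phenylethylamine; 3 pent-1-en-3-one
Product: 6 (7R)-7-methyl-7-(3-oxopentyl)-1,4-dioxaspiro[4.5]decan-8-one, via ketimine 4 (not isolated), via Michael-adduct ketimine 5 (not isolated)
Conditions: 2, TsOH (cat.), toluene, reflux, Dean–Stark; then 3, THF, 45 °C, 4 d; then 10% aq AcOH, 23 °C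
Reagents that add atoms: pent-1-en-3-one, C=CC(=O)CC; water, O
Why: Chiral-imine (d'Angelo) asymmetric Michael addition, in which the more substituted enamine tautomer of 4 adds to 3 on the face anti to the phenyl group and so sets the quaternary C10 centre (the 10β-methyl of the target), after which mild acid releases the auxiliary and leaves the dioxolane intact.

**Step 2**
Reactants: 6 (7R)-diketone
Product: 7 8,8-ethylenedioxy-11,12,13-trinoreudesm-4-en-3-one (10β-methyl)
Conditions: NaOMe, MeOH, 60 °C
Reagents that add atoms: none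
Why: Intramolecular aldol condensation (second stage of the Robinson annulation) closes ring A onto the ring B ketone without creating a stereocentre or disturbing the quaternary one.

**Step 3**
Reactants: 7 enone ketal
Product: 9 8,8-ethylenedioxy-5αH-11,12,13-trinoreudesm-3-en-3-yl trifluoromethanesulfonate, via lithium enolate 8 (not isolated)
Conditions: Li (2.2 equiv), t-BuOH (1 equiv), NH3/THF, −78 °C; NH3 off; then PhNTf2, THF, 0 °C
Reagents that add atoms: N-phenylbis(trifluoromethanesulfonimide), O=S(=O)(N(c1ccccc1)S(=O)(=O)C(F)(F)F)C(F)(F)F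
Why: Dissolving-metal conjugate reduction protonates C5 axially to give the trans ring fusion (5α-H), and the regiodefined C3–C4 enolate 8 is trapped on oxygen before it can equilibrate (reductive enol triflation).

**Step 4**
Reactants: 9 enol triflate
Product: 11 5αH-11,12,13-trinoreudesm-3-en-8-one, via alkene ketal 10 (not isolated)
Conditions: Pd(OAc)2 (5 mol%), PPh3, Bu3N, HCO2H, DMF, 60 °C; then 1 M HCl, THF, 23 °C
Reagents that add atoms: water, O
Why: Oxidative addition of the enol triflate to zerovalent palladium, formate-to-hydride exchange with loss of CO2 and reductive elimination leave the trisubstituted 3-ene in place (palladium-catalysed formate reduction), and dilute acid then hydrolyses the dioxolane to the C8 ketone.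

**Step 5**
Reactants: 11 nor-ketone; 12 acetone
Product: 14 11-hydroxy-5αH-eudesm-3-en-8-one (C7 epimers), via lithium enolate 13 (not isolated)
Conditions: LiN(iPr)2, THF, −78 °C; then acetone, −78 °C; AcOH quench at −78 °C
Reagents that add atoms: acetone, CC(C)=O
Why: Kinetic deprotonation by the hindered amide occurs at C7, not at the neopentyl C9, and the enolate adds to acetone (directed aldol addition); the C7 centre is erased in step 6, so its configuration does not matter.

**Step 6**
Reactants: 14 aldol adduct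
Product: 16 5αH-eudesma-3,7(11)-dien-8-one, via mesylate 15 (not isolated)
Conditions: MsCl, Et3N, CH2Cl2, 0 °C; then DBU, 23 °C
Reagents that add atoms: none
Why: Mesylation of the tertiary alcohol through sulfene and E1cB elimination across the acidic C7–H give the conjugated tetrasubstituted alkene (aldol dehydration), DBU also drawing any isopropenyl isomer into conjugation.

**Step 7**
Reactants: 17 angelic acid (2.0 equiv)
Product: 18 bis[(Z)-2-methylbut-2-enoyl] peroxide
Conditions: 17 (2.0 equiv), DCC (2.0 equiv), urea–H2O2 (1.0 equiv), CH2Cl2, −10 °C, dark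
Reagents that add atoms: angelic acid, C/C=C(/C)C(=O)O; hydrogen peroxide, OO
Why: Carbodiimide coupling joins two molecules of 17 through the two oxygens of one hydrogen peroxide (standard diacyl peroxide synthesis: O-acylisourea, then peracid, then a second O-acylisourea); it runs cold, neutral and without a nucleophilic catalyst, so the Z-alkene is not isomerised.

**Step 8**
Reactants: 16 dienone; 18 peroxide
Product: 20 3α-angeloyloxy-4α-hydroxy-5αH-eudesm-7(11)-en-8-one, via dioxolan-2-ylium angelate 19 (not isolated)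
Conditions: 18 (1.5 equiv), (CF3)2CHOH/CH2Cl2 1:1, 0 → 23 °C, dark; then H2O, 23 °C
Reagents that add atoms: bis[(Z)-2-methylbut-2-enoyl] peroxide, C/C=C(/C)C(=O)OOC(=O)/C(C)=C\C; water, O
Why: Proposed new method: the electron-rich 3-ene attacks the O–O bond of the diacyl peroxide (activated by hydrogen bonding to the fluorinated alcohol) axially at C3 from the α-face, anti to the C10 methyl. The incipient tertiary C4 cation is closed on the same face by the carbonyl oxygen of the new ester to give the cis-fused dioxolan-2-ylium ion 19, and water opens its hemiorthoester with stereoelectronic control to the axial C3 ester and the equatorial tertiary C4 hydroxyl. One step thus sets both oxygen stereocentres and differentiates the two oxygens, while the conjugated 7(11)-alkene is too electron-poor to react. The closest known reaction type is the metal-free syn-dihydroxylation of alkenes with cyclic malonoyl or phthaloyl peroxides; it has not been shown with an acyclic unsaturated diacyl peroxide or on an unactivated trisubstituted cycloalkene.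

**Step 9**
Reactants: 20 hydroxy angelate
Product: 21 4α-acetoxy-3α-angeloyloxy-5αH-eudesm-7(11)-en-8-one
Conditions: Ac2O, 4-(dimethylamino)pyridine, Et3N, CH2Cl2, 40 °C
Reagents that add atoms: acetic anhydride, CC(=O)OC(C)=O
Why: Acylation catalysed by 4-(dimethylamino)pyridine (acylpyridinium) acetylates the equatorial tertiary C4 hydroxyl; acyl migration from the secondary to the tertiary oxygen is not favoured, and the conditions are too mild to isomerise the angelate.

**Step 10**
Reactants: 21 diester
Product: 23 4α-acetoxy-3α-angeloyloxy-11-hydroxy-5αH-eudesm-6-en-8-one (target CNP0351454.1), via hydroperoxide 22 (not isolated)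
Conditions: O2, meso-tetraphenylporphyrin (cat.), visible light, CH2Cl2, −20 °C; then PPh3, 0 °C
Reagents that add atoms: oxygen, O=O
Why: Schenck ene reaction of singlet oxygen with the s-cis locked enone, where the carbonyl directs abstraction of the allylic hydrogen geminal to it (axial 6β-H) so that the hydroperoxide lands on C11 and the alkene moves to C6–C7 (no new stereocentre; the electron-poor angelate reacts far more slowly), and PPh3 then reduces the hydroperoxide to the alcohol.

**Compound list**
1 | 7-methyl-1,4-dioxaspiro[4.5]decan-8-one (racemic) | CC1CC2(CCC1=O)OCCO2 | starting material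
2 | (R)-1-phenylethylamine | C[C@@H](N)c1ccccc1 | starting material
3 | pent-1-en-3-one | C=CC(=O)CC | starting material
4 | N-[(R)-1-phenylethyl] ketimine of 1 | CC1CC2(CCC1=N[C@H](C)c1ccccc1)OCCO2 | intermediate
5 | N-[(R)-1-phenylethyl] ketimine of 6 (7R) | CCC(=O)CC[C@]1(C)CC2(CCC1=N[C@H](C)c1ccccc1)OCCO2 | intermediate
6 | (7R)-7-methyl-7-(3-oxopentyl)-1,4-dioxaspiro[4.5]decan-8-one | CCC(=O)CC[C@]1(C)CC2(CCC1=O)OCCO2 | intermediate
7 | 8,8-ethylenedioxy-11,12,13-trinoreudesm-4-en-3-one (10β-methyl) | O=C1CC[C@]2(C)CC3(CCC2=C1C)OCCO3 | intermediate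
8 | lithium 8,8-ethylenedioxy-5αH-11,12,13-trinoreudesm-3-en-3-olate | CC1=C(O[Li])CC[C@]2(C)CC3(OCCO3)CC[C@@H]12 | intermediate
9 | 8,8-ethylenedioxy-5αH-11,12,13-trinoreudesm-3-en-3-yl trifluoromethanesulfonate | CC1=C(OS(=O)(=O)C(F)(F)F)CC[C@]2(C)CC3(OCCO3)CC[C@@H]12 | intermediate
10 | 8,8-ethylenedioxy-5αH-11,12,13-trinoreudesm-3-ene | CC1=CCC[C@]2(C)CC3(OCCO3)CC[C@@H]12 | intermediate
11 | 5αH-11,12,13-trinoreudesm-3-en-8-one (10β-methyl, trans-fused) | CC1=CCC[C@]2(C)CC(=O)CC[C@@H]12 | intermediate
12 | acetone | CC(C)=O | starting material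
13 | lithium 5αH-11,12,13-trinoreudesma-3,7-dien-8-olate | CC1=CCC[C@]2(C)CC(O[Li])=CC[C@@H]12 | intermediate
14 | 11-hydroxy-5αH-eudesm-3-en-8-one (C7 epimers) | CC1=CCC[C@]2(C)CC(=O)C(C(C)(C)O)C[C@@H]12 | intermediate
15 | 11-methanesulfonyloxy-5αH-eudesm-3-en-8-one | CC1=CCC[C@]2(C)CC(=O)C(C(C)(C)OS(C)(=O)=O)C[C@@H]12 | intermediate
16 | 5αH-eudesma-3,7(11)-dien-8-one | CC1=CCC[C@]2(C)CC(=O)C(=C(C)C)C[C@@H]12 | intermediate
17 | angelic acid, (Z)-2-methylbut-2-enoic acid | C/C=C(/C)C(=O)O | starting material
18 | bis[(Z)-2-methylbut-2-enoyl] peroxide (from two molecules of 17) | C/C=C(/C)C(=O)OOC(=O)/C(C)=C\C | intermediate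
19 | 3α,4α-cis-fused 2-[(Z)-but-2-en-2-yl]-1,3-dioxolan-2-ylium ion on C3/C4 of 16, angelate salt | C/C=C(/C)C1=[O+][C@@H]2CC[C@]3(C)CC(=O)C(=C(C)C)C[C@H]3[C@]2(C)O1.C/C=C(/C)C(=O)[O-] | intermediate
20 | 3α-angeloyloxy-4α-hydroxy-5αH-eudesm-7(11)-en-8-one | C/C=C(/C)C(=O)O[C@@H]1CC[C@]2(C)CC(=O)C(=C(C)C)C[C@H]2[C@]1(C)O | intermediate
21 | 4α-acetoxy-3α-angeloyloxy-5αH-eudesm-7(11)-en-8-one | C/C=C(/C)C(=O)O[C@@H]1CC[C@]2(C)CC(=O)C(=C(C)C)C[C@H]2[C@]1(C)OC(C)=O | intermediate
22 | 4α-acetoxy-3α-angeloyloxy-11-hydroperoxy-5αH-eudesm-6-en-8-one | C/C=C(/C)C(=O)O[C@@H]1CC[C@]2(C)CC(=O)C(C(C)(C)OO)=C[C@H]2[C@]1(C)OC(C)=O | intermediate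
23 | 4α-acetoxy-3α-angeloyloxy-11-hydroxy-5αH-eudesm-6-en-8-one | C/C=C(/C)C(=O)O[C@@H]1CC[C@]2(C)CC(=O)C(C(C)(C)O)=C[C@H]2[C@]1(C)OC(C)=O | target

**Step count**
Total: 10 steps. Longest linear sequence: 9 steps (1 to 6, then 8 to 10); step 7 makes the reagent 18 from two molecules of 17.

**Three steps most likely to fail**

Step 8 (the proposed new step): the acyclic peroxide may be too weak an oxygen electrophile, or the C4 cation may lose a proton instead of closing. The fallback uses known chemistry and sets out from 16. OsO4 (2 mol%) with N-methylmorpholine N-oxide in acetone/water dihydroxylates the 3-ene from the α-face and leaves the conjugated alkene alone, giving 3α,4α-dihydroxy-5αH-eudesm-7(11)-en-8-one F1. Angelic acid 17, pre-activated with 2,4,6-trichlorobenzoyl chloride and Et3N and then heated with F1 in toluene at 80 °C, acylates only the secondary hydroxyl, and the route is rejoined at 20.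

Step 9: the hindered tertiary hydroxyl may resist acetylation under conditions the angelate tolerates. The fallback installs the acetate before the angelate, so that forcing conditions can be used. It sets out from 16 and passes through the diol F1 made as above. TBSOTf (1.1 equiv) and 2,6-lutidine at −78 °C silylate the secondary hydroxyl to give 3α-tert-butyldimethylsilyloxy-4α-hydroxy-5αH-eudesm-7(11)-en-8-one F2. Ac2O, 4-(dimethylamino)pyridine and Et3N at 60 °C give 4α-acetoxy-3α-tert-butyldimethylsilyloxy-5αH-eudesm-7(11)-en-8-one F3. HF·pyridine in MeCN, which is acidic and so does not promote acetyl migration, gives 4α-acetoxy-3α-hydroxy-5αH-eudesm-7(11)-en-8-one F4. Angeloylation with the mixed 2,4,6-trichlorobenzoic anhydride as above rejoins the route at 21.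

Step 10: hydrogen abstraction from the C11 methyl groups or attack on the angelate could compete. The fallback takes the C11 oxygen from acetone instead of O2 and makes the C6–C7 alkene by dehydrogenation. It sets out from 14. TESOTf and 2,6-lutidine give 11-triethylsilyloxy-5αH-eudesm-3-en-8-one F5. IBX in DMSO at 70 °C, where only C6–C7 can be desaturated because C10 is quaternary, gives 11-triethylsilyloxy-5αH-eudesma-3,6-dien-8-one F6. The chemistry of step 8 gives 3α-angeloyloxy-4α-hydroxy-11-triethylsilyloxy-5αH-eudesm-6-en-8-one F7. Acetylation as in step 9 gives 4α-acetoxy-3α-angeloyloxy-11-triethylsilyloxy-5αH-eudesm-6-en-8-one F8. HF·pyridine then removes the silyl group and the route is rejoined at 23.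

**Further compounds**
F1 | step 8 | 3α,4α-dihydroxy-5αH-eudesm-7(11)-en-8-one | O[C@@H]1CC[C@]2(C)CC(=O)C(=C(C)C)C[C@H]2[C@]1(C)O
F2 | step 9 | 3α-tert-butyldimethylsilyloxy-4α-hydroxy-5αH-eudesm-7(11)-en-8-one | CC(C)(C)[Si](C)(C)O[C@@H]1CC[C@]2(C)CC(=O)C(=C(C)C)C[C@H]2[C@]1(C)O
F3 | step 9 | 4α-acetoxy-3α-tert-butyldimethylsilyloxy-5αH-eudesm-7(11)-en-8-one | CC(C)(C)[Si](C)(C)O[C@@H]1CC[C@]2(C)CC(=O)C(=C(C)C)C[C@H]2[C@]1(C)OC(C)=O
F4 | step 9 | 4α-acetoxy-3α-hydroxy-5αH-eudesm-7(11)-en-8-one | O[C@@H]1CC[C@]2(C)CC(=O)C(=C(C)C)C[C@H]2[C@]1(C)OC(C)=O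
F5 | step 10 | 11-triethylsilyloxy-5αH-eudesm-3-en-8-one (C7 epimers) | CC1=CCC[C@]2(C)CC(=O)C(C(C)(C)O[Si](CC)(CC)CC)C[C@@H]12
F6 | step 10 | 11-triethylsilyloxy-5αH-eudesma-3,6-dien-8-one | CC1=CCC[C@]2(C)CC(=O)C(C(C)(C)O[Si](CC)(CC)CC)=C[C@@H]12
F7 | step 10 | 3α-angeloyloxy-4α-hydroxy-11-triethylsilyloxy-5αH-eudesm-6-en-8-one | C/C=C(/C)C(=O)O[C@@H]1CC[C@]2(C)CC(=O)C(C(C)(C)O[Si](CC)(CC)CC)=C[C@H]2[C@]1(C)O
F8 | step 10 | 4α-acetoxy-3α-angeloyloxy-11-triethylsilyloxy-5αH-eudesm-6-en-8-one | C/C=C(/C)C(=O)O[C@@H]1CC[C@]2(C)CC(=O)C(C(C)(C)O[Si](CC)(CC)CC)=C[C@H]2[C@]1(C)OC(C)=O
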